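**Assumptions.** The target has no stereocentres and no E/Z-isomerism (both alkenes end in CMe2), so it is achiral and no stereocontrol is needed. Simple reagents (MOMCl, prenyl bromide, NBS, CO2, MeI, etc.) are named with SMILES under each step and are not numbered.

## Retrosynthetic overview

1. Target 14 ← tri-MOM ether 13 by global MOM removal.
2. 13 ← one-pot three-component coupling (new): potassium aryloxide of ring-B phenol 8 + 3,5-bis(MOMO)benzyne (from 12) + CO2, then MeI. This forms the diaryl ether C–O bond and the aryl–CO2Me C–C bond together.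
3. 8 ← 3,4-dimethoxyphenol (1): C3' prenyl by ortho-Claisen of a 1,1-dimethylallyl ether, the C1' oxygen by MOM-directed lithiation/borylation/oxidation, C4' prenyl by para-Claisen–Cope of the O-prenyl ether.
4. 12 ← phloroglucinol (9): bis-MOM protection, ortho-bromination, retro-Brook/triflation.
5. No ring is formed; both benzene rings are bought. Ring B is fully substituted first, then ring A is introduced as the aryne.

## Route

**Step 1**
Reactants: 1, 3,4-dimethoxyphenol
Product: 2, 1,2-dimethoxy-4-[(2-methylbut-3-yn-2-yl)oxy]benzene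
Conditions: 3-chloro-3-methylbut-1-yne, DBU, CuCl2·2H2O (cat.), MeCN, 0 °C
Reagents that add atoms: 3-chloro-3-methylbut-1-yne, CC(C)(Cl)C#C
Why: Cu-catalysed O-propargylation of a phenol with a tertiary propargyl chloride (via a copper allenylidene/propargyl cation) gives the 1,1-dimethylpropargyl aryl ether cleanly.

**Step 2**
Reactants: 2, 1,2-dimethoxy-4-[(2-methylbut-3-yn-2-yl)oxy]benzene
Product: 3, 1,2-dimethoxy-4-[(2-methylbut-3-en-2-yl)oxy]benzene
Conditions: H2 (1 atm), Lindlar catalyst, quinoline, EtOAc, rt
Reagents that add atoms: none (H2 adds only hydrogen)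
Why: Lindlar semi-hydrogenation stops at the terminal alkene and leaves the aryl ether intact.

**Step 3**
Reactants: 3, 1,2-dimethoxy-4-[(2-methylbut-3-en-2-yl)oxy]benzene
Product: 4, 4,5-dimethoxy-2-(3-methylbut-2-en-1-yl)phenol
Conditions: PhNEt2, 140 °C
Reagents that add atoms: none
Why: Aromatic ortho-Claisen rearrangement of the 1,1-dimethylallyl ether delivers a normal prenyl group to the less hindered ortho carbon (para to OMe), the site favoured for 3,4-dimethoxyphenyl ethers.

**Step 4**
Reactants: 4, 4,5-dimethoxy-2-(3-methylbut-2-en-1-yl)phenol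
Product: 5, 1,2-dimethoxy-4-(methoxymethoxy)-5-(3-methylbut-2-en-1-yl)benzene
Conditions: MOMCl, i-Pr2NEt, CH2Cl2, 0 °C → rt
Reagents that add atoms: chloromethyl methyl ether (MOMCl), COCCl
Why: Standard phenol MOM etherification, which also installs the directing group for step 5.

**Step 5**
Reactants: 5, 1,2-dimethoxy-4-(methoxymethoxy)-5-(3-methylbut-2-en-1-yl)benzene
Product: 6, 2,3-dimethoxy-6-(methoxymethoxy)-5-(3-methylbut-2-en-1-yl)phenol
Conditions: n-BuLi, THF, 0 °C; B(OMe)3, −78 °C → rt; H2O2, aq NaOH, 0 °C
Reagents that add atoms: hydrogen peroxide, OO (trimethyl borate, COB(OC)OC, is transient and leaves no atoms)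
Why: Directed ortho-metalation occurs at the only C–H flanked by two oxygens (OMOM and OMe), and borylation then basic peroxide oxidation gives the phenol without touching the alkene.

**Step 6**
Reactants: 6, 2,3-dimethoxy-6-(methoxymethoxy)-5-(3-methylbut-2-en-1-yl)phenol
Product: 7, 1,2-dimethoxy-4-(methoxymethoxy)-5-(3-methylbut-2-en-1-yl)-3-[(3-methylbut-2-en-1-yl)oxy]benzene
Conditions: prenyl bromide, K2CO3, DMF, rt
Reagents that add atoms: prenyl bromide (1-bromo-3-methylbut-2-ene), CC(C)=CCBr
Why: Williamson O-alkylation of the phenoxide in a polar aprotic solvent gives the O-prenyl ether.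

**Step 7**
Reactants: 7, the O-prenyl ether from step 6
Product: 8, 2,3-dimethoxy-6-(methoxymethoxy)-4,5-bis(3-methylbut-2-en-1-yl)phenol
Conditions: PhNEt2, 190 °C (sealed tube)
Reagents that add atoms: none
Why: Para-Claisen–Cope rearrangement: both ortho positions are blocked, so the ortho-dienone from the first [3,3] shift undergoes a Cope shift to the only free (para) carbon, giving a normal prenyl group and regenerating the phenol needed for coupling.

**Step 8**
Reactants: 9, phloroglucinol (benzene-1,3,5-triol)
Product: 10, 3,5-bis(methoxymethoxy)phenol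
Conditions: MOMCl (2.1 equiv), i-Pr2NEt, THF/DMF, 0 °C → rt; chromatography
Reagents that add atoms: MOMCl, COCCl
Why: Statistical bis-etherification of a symmetric triol (about 40% expected); mono- and tris-ethers are separable and recyclable.

**Step 9**
Reactants: 10, 3,5-bis(methoxymethoxy)phenol
Product: 11, 2-bromo-3,5-bis(methoxymethoxy)phenol
Conditions: NBS, i-Pr2NH (cat.), CH2Cl2, −78 → 0 °C
Reagents that add atoms: N-bromosuccinimide, O=C1CCC(=O)N1Br
Why: Amine-catalysed, hydrogen-bond-directed electrophilic bromination of a phenol is ortho-selective, and the two equivalent ortho sites are also less hindered than C4.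

**Step 10**
Reactants: 11, 2-bromo-3,5-bis(methoxymethoxy)phenol
Product: 12, 3,5-bis(methoxymethoxy)-2-(trimethylsilyl)phenyl trifluoromethanesulfonate
Conditions: HMDS, THF, 70 °C, concentrate; n-BuLi, THF, −100 → −78 °C; Tf2O, −78 °C
Reagents that add atoms: hexamethyldisilazane, C[Si](C)(C)N[Si](C)(C)C; triflic anhydride, O=S(=O)(OS(=O)(=O)C(F)(F)F)C(F)(F)F
Why: O-silylation, Br/Li exchange, retro-Brook O→C silyl migration and triflation of the resulting phenoxide is the standard one-pot route to Kobayashi aryne precursors, placing TMS exactly where Br was.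

**Step 11**
Reactants: 8, 2,3-dimethoxy-6-(methoxymethoxy)-4,5-bis(3-methylbut-2-en-1-yl)phenol; 12, 3,5-bis(methoxymethoxy)-2-(trimethylsilyl)phenyl triflate (1.5 equiv)
Product: 13, methyl 2-[2,3-dimethoxy-6-(methoxymethoxy)-4,5-bis(3-methylbut-2-en-1-yl)phenoxy]-4,6-bis(methoxymethoxy)benzoate
Conditions: 8, KH, THF, 0 °C; then 12, KF, 18-crown-6, CO2 (1 atm), THF, 0 °C → rt; then MeI, DMF, rt
Reagents that add atoms: carbon dioxide, O=C=O; iodomethane, CI
Why: Proposed new method: carboxylative aryloxylation of an aryne — the preformed, proton-free potassium aryloxide (fully substituted, so only O-attack is possible) adds to fluoride-generated 3,5-bis(MOMO)benzyne at C1, distal to the 3-OMOM group as dictated by aryne distortion; the resulting 2-aryloxy aryl anion, stabilised by the flanking OMOM and lacking any proton source or internal electrophile, is trapped by CO2, and MeI esterifies the carboxylate in situ; the closest known reactions are the aryne/amine/CO2 three-component coupling to anthranilates and fluoride-mediated O-arylation of phenols by arynes.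

**Step 12**
Reactants: 13, the tri-MOM ether from step 11
Product: 14, 4-methylhydroatrovirinone, methyl 2-[6-hydroxy-2,3-dimethoxy-4,5-bis(3-methylbut-2-en-1-yl)phenoxy]-4,6-dihydroxybenzoate
Conditions: HCl (ca. 1 M in MeOH), 0 °C → rt, quench at full conversion
Reagents that add atoms: none
Why: Mild acid-catalysed acetal methanolysis removes all three phenolic MOM groups while the methyl ester (in MeOH), the aryl methyl ethers and, under these dilute low-temperature conditions, the prenyl alkenes are retained.

## Compound list

1 | 3,4-dimethoxyphenol | COc1ccc(O)cc1OC | starting material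
2 | 1,2-dimethoxy-4-[(2-methylbut-3-yn-2-yl)oxy]benzene | COc1ccc(OC(C)(C)C#C)cc1OC | intermediate
3 | 1,2-dimethoxy-4-[(2-methylbut-3-en-2-yl)oxy]benzene | COc1ccc(OC(C)(C)C=C)cc1OC | intermediate
4 | 4,5-dimethoxy-2-(3-methylbut-2-en-1-yl)phenol | COc1cc(O)c(CC=C(C)C)cc1OC | intermediate
5 | 1,2-dimethoxy-4-(methoxymethoxy)-5-(3-methylbut-2-en-1-yl)benzene | COCOc1cc(OC)c(OC)cc1CC=C(C)C | intermediate
6 | 2,3-dimethoxy-6-(methoxymethoxy)-5-(3-methylbut-2-en-1-yl)phenol | COCOc1c(O)c(OC)c(OC)cc1CC=C(C)C | intermediate
7 | 1,2-dimethoxy-4-(methoxymethoxy)-5-(3-methylbut-2-en-1-yl)-3-[(3-methylbut-2-en-1-yl)oxy]benzene | COCOc1c(OCC=C(C)C)c(OC)c(OC)cc1CC=C(C)C | intermediate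
8 | 2,3-dimethoxy-6-(methoxymethoxy)-4,5-bis(3-methylbut-2-en-1-yl)phenol | COCOc1c(O)c(OC)c(OC)c(CC=C(C)C)c1CC=C(C)C | intermediate
9 | phloroglucinol (benzene-1,3,5-triol) | Oc1cc(O)cc(O)c1 | starting material
10 | 3,5-bis(methoxymethoxy)phenol | COCOc1cc(O)cc(OCOC)c1 | intermediate
11 | 2-bromo-3,5-bis(methoxymethoxy)phenol | COCOc1cc(O)c(Br)c(OCOC)c1 | intermediate
12 | 3,5-bis(methoxymethoxy)-2-(trimethylsilyl)phenyl trifluoromethanesulfonate | COCOc1cc(OCOC)c([Si](C)(C)C)c(OS(=O)(=O)C(F)(F)F)c1 | intermediate
13 | methyl 2-[2,3-dimethoxy-6-(methoxymethoxy)-4,5-bis(3-methylbut-2-en-1-yl)phenoxy]-4,6-bis(methoxymethoxy)benzoate | COCOc1cc(OCOC)c(C(=O)OC)c(Oc2c(OCOC)c(CC=C(C)C)c(CC=C(C)C)c(OC)c2OC)c1 | intermediate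
14 | 4-methylhydroatrovirinone, methyl 2-[6-hydroxy-2,3-dimethoxy-4,5-bis(3-methylbut-2-en-1-yl)phenoxy]-4,6-dihydroxybenzoate | COC(=O)c1c(O)cc(O)cc1Oc1c(O)c(CC=C(C)C)c(CC=C(C)C)c(OC)c1OC | target

## Summary

Total steps: 12. Longest linear sequence: 9 (steps 1–7, 11, 12); steps 8–10 form the three-step side branch.

Three steps most likely to fail:

1. **Step 11 (proposed new aryne/aryloxide/CO2 coupling).** Risks are protonation of the aryl anion (giving the ester-free diaryl ether), sequestration of the phenoxide as its carbonate, triflyl transfer to the phenoxide, and aryne-ene reaction with the prenyl groups. Fallback (known chemistry): convert methyl 2,4,6-trihydroxybenzoate into methyl 2,4-bis(methoxymethoxy)-6-(trifluoromethylsulfonyloxy)benzoate (MOMCl ×2, then Tf2O) and join it to 8 by Pd-catalysed (bulky biarylphosphine) or Cu-mediated Ullmann diaryl ether coupling, with the ester already in place.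

2. **Step 7 (para-Claisen–Cope into a position flanked by OMe and prenyl).** Risks are thermal loss of the prenyl group (retro-ene to phenol 6) and low conversion. Fallback: intermolecular Friedel–Crafts C-prenylation of phenol 6 with 2-methylbut-3-en-2-ol/BF3·OEt2; regiochemistry is forced because 6 has a single unsubstituted ring carbon, and the MOM group is re-installed if it is lost.

3. **Step 12 (acidic global MOM removal next to an ortho-prenyl phenol).** The risk is acid-catalysed cyclisation of the C2'-OH onto the C3' prenyl to give a 2,2-dimethylchroman, or alkene hydration. Fallback: change the protecting-group strategy to SEM ethers on both fragments (same directed-metalation and aryne chemistry) and unmask with fluoride (TBAF, THF/DMPU), so no acid is used.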